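**Retrosynthetic overview**
- The last bonds formed are the aryl C1–C(=O) bond to the second dichloropyrrole (Friedel–Crafts aroylation with the pyrrole acid chloride) and the free C4–OH (methyl ether cleavage). This leads back to 1-(4,5-dichloropyrrol-2-yl)-3-(2-hydroxy-6-methoxyphenyl)propan-1-one.
- That ketophenol is a masked 3-aroylcoumarin: conjugate reduction of C3=C4, lactone hydrolysis and loss of the lactone carbonyl as carbon dioxide.
- The coumarin is assembled in one step from 3-methoxybenzyne, DMF and the pyrrolyl keto ester. The feature used: on the benzene ring of the target, C2–O and the benzylic C3–CH2 are neighbours, and C3 carries C4–O on its other side. This contiguous O/C/O pattern is what 3-methoxybenzyne gives on inserting into a formamide C=O.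
- Ring order: the benzene and both pyrrole rings are bought. The only ring closed is the pyranone of the coumarin (key step), and it is opened again in the decarboxylation. Both pyrrole units come from 4,5-dichloro-1H-pyrrole-2-carboxylic acid.

Key step: step 2

Assumption: both pyrrole N–H groups are carried unprotected, because the 2-acyl-4,5-dichloropyrrole nitrogen is a poor nucleophile and DMF, used as solvent, should intercept the aryne before it does.

**Step 1**
Reactants: 1 4,5-dichloro-1H-pyrrole-2-carboxylic acid; 2 potassium methyl malonate
Product: 5 methyl 3-(4,5-dichloro-1H-pyrrol-2-yl)-3-oxopropanoate, via acyl imidazolide 3 (not isolated), via acylmalonic half ester 4 (not isolated)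
Conditions: CDI (1.1 equiv), THF, 25 °C; then 2 (2 equiv), MgCl2 (2 equiv), Et3N, THF, 25 to 50 °C; aq. HCl work-up
Reagents that add atoms: 1,1'-carbonyldiimidazole, O=C(n1ccnc1)n1ccnc1 (its imidazol-1-yl group sits in intermediate 3 only; none of its atoms stays in 5)
Why: Masamune–Brooks homologation, in which the mild acyl imidazolide 3 C-acylates the malonate half-ester enolate formed with MgCl2 and Et3N and the acylmalonate 4 loses carbon dioxide on acidification, a sequence that should tolerate the unprotected pyrrole N–H.

**Step 2**
Reactants: 5 methyl 3-(4,5-dichloro-1H-pyrrol-2-yl)-3-oxopropanoate; 6 2-methoxy-6-(trimethylsilyl)phenyl trifluoromethanesulfonate; 7 N,N-dimethylformamide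
Product: 12 3-(4,5-dichloro-1H-pyrrole-2-carbonyl)-5-methoxy-2H-chromen-2-one, via 3-methoxybenzyne 8 (not isolated), via aminobenzoxete 9 (not isolated), via amino quinone methide 10 (not isolated), via phenoxide adduct 11 (not isolated)
Conditions: CsF (4 equiv), DMF (solvent), 25 °C; 6 (1.5 equiv) added slowly
Reagents that add atoms: none
Why: Fluoride removes the silyl group of 6 and triflate departs to give 3-methoxybenzyne 8, whose strained triple bond is attacked by the carbonyl oxygen of the solvent DMF; the aryl anion closes on the iminium carbon (formal [2+2]) to benzoxete 9, which opens to the amino-substituted ortho-quinone methide 10. The enolate of 5 adds to the exocyclic carbon of 10 (Michael addition) to give phenoxide 11, which expels dimethylamine and lactonises onto the methyl ester (6-exo-trig acyl substitution, loss of methanol) to give the aromatic coumarin 12. This is the known three-component coupling of arynes, formamides and active methylene compounds to coumarins, applied here to a heteroaryl keto ester. The selectivity that matters is the orientation of the aryne: the inductively withdrawing methoxy group beside the triple bond sends the oxygen nucleophile to the distal carbon so that the negative charge develops next to methoxy, which places the new C–C bond between the two oxygens and the methoxy group at C5 of the coumarin. No stereocentre is formed. Chemoselectivity against N-arylation of the acidic pyrrole N–H and against direct arylation of the enolate rests on DMF being present in large excess as solvent and on slow release of the aryne.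

**Step 3**
Reactants: 12 3-(4,5-dichloro-1H-pyrrole-2-carbonyl)-5-methoxy-2H-chromen-2-one
Product: 13 3-(4,5-dichloro-1H-pyrrole-2-carbonyl)-5-methoxy-3,4-dihydro-2H-chromen-2-one (racemic)
Conditions: Hantzsch ester (diethyl 2,6-dimethyl-1,4-dihydropyridine-3,5-dicarboxylate, 1.3 equiv), AcOH (10 mol %), toluene, 80 °C
Reagents that add atoms: none
Why: Conjugate transfer hydrogenation, in which the C3=C4 bond of a 3-acylcoumarin (an alkylidene activated by both ketone and lactone) accepts hydride at C4 from the dihydropyridine while the aryl ketone and the C–Cl bonds stay untouched; the new C3 stereocentre forms racemic and is removed in step 4.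

**Step 4**
Reactants: 13 3-(4,5-dichloro-1H-pyrrole-2-carbonyl)-5-methoxy-3,4-dihydro-2H-chromen-2-one
Product: 15 1-(4,5-dichloro-1H-pyrrol-2-yl)-3-(2-hydroxy-6-methoxyphenyl)propan-1-one, via beta-keto acid 14 (not isolated)
Conditions: 6 M aq. HCl, AcOH, 100 °C
Reagents that add atoms: water, O (its oxygen enters intermediate 14 and leaves again in the carbon dioxide; 15 keeps only hydrogen from it)
Why: Acid-mediated lactone hydrolysis followed by thermal decarboxylation of beta-keto acid 14 (ketonic cleavage of a beta-keto ester), which erases the C3 stereocentre and should leave the acid-stable dichloropyrrolyl ketone and the methyl ether in place.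

**Step 5**
Reactants: 1 4,5-dichloro-1H-pyrrole-2-carboxylic acid
Product: 16 4,5-dichloro-1H-pyrrole-2-carbonyl chloride
Conditions: (COCl)2 (1.5 equiv), DMF (cat.), CH2Cl2, 0 to 25 °C; evaporated and used crude
Reagents that add atoms: oxalyl chloride, O=C(Cl)C(=O)Cl
Why: Standard acid chloride formation through the chloroiminium species from oxalyl chloride and catalytic DMF; the electron-poor dichloropyrrole ring is not attacked and the chloride is used at once to limit self-condensation through the N–H.

**Step 6**
Reactants: 15 1-(4,5-dichloro-1H-pyrrol-2-yl)-3-(2-hydroxy-6-methoxyphenyl)propan-1-one; 16 4,5-dichloro-1H-pyrrole-2-carbonyl chloride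
Product: 17 1-(4,5-dichloro-1H-pyrrol-2-yl)-3-[3-(4,5-dichloro-1H-pyrrole-2-carbonyl)-2-hydroxy-6-methoxyphenyl]propan-1-one
Conditions: 16 (1.2 equiv), AlCl3 (4.5 equiv), 1,2-dichloroethane, 0 to 60 °C; aq. HCl work-up
Reagents that add atoms: none
Why: Friedel–Crafts acylation (any O-aroyl ester formed first should converge by Fries rearrangement) at the position para to methoxy and ortho to the AlCl3-bound phenol oxygen, the most electron-rich site of this 3-methoxyphenol-type ring, as in the classical preparation of 2-hydroxy-4-methoxyaryl ketones; attack at the other position para to oxygen would give the same target after step 7, and the acyl- and chloro-deactivated pyrrole rings should not compete.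

**Step 7**
Reactants: 17 1-(4,5-dichloro-1H-pyrrol-2-yl)-3-[3-(4,5-dichloro-1H-pyrrole-2-carbonyl)-2-hydroxy-6-methoxyphenyl]propan-1-one
Product: 18 dihydrotetrachlorizine
Conditions: BBr3 (6 equiv), CH2Cl2, −78 to 25 °C; then H2O
Reagents that add atoms: none
Why: Aryl methyl ether cleavage with BBr3 (bromide attack on the O-methyl group of the boron-complexed ether), a standard demethylation that aryl ketones, phenols and chlorinated acylpyrroles should withstand.

**Compound list**
1 | 4,5-dichloro-1H-pyrrole-2-carboxylic acid | OC(=O)c1cc(Cl)c(Cl)[nH]1 | starting material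
2 | potassium methyl malonate (potassium 3-methoxy-3-oxopropanoate) | COC(=O)CC(=O)[O-].[K+] | starting material
3 | (4,5-dichloro-1H-pyrrol-2-yl)(1H-imidazol-1-yl)methanone (formed in the flask, not isolated) | O=C(c1cc(Cl)c(Cl)[nH]1)n1ccnc1 | intermediate
4 | 2-(4,5-dichloro-1H-pyrrole-2-carbonyl)-3-methoxy-3-oxopropanoic acid (formed in the flask as its carboxylate, not isolated) | COC(=O)C(C(O)=O)C(=O)c1cc(Cl)c(Cl)[nH]1 | intermediate
5 | methyl 3-(4,5-dichloro-1H-pyrrol-2-yl)-3-oxopropanoate | COC(=O)CC(=O)c1cc(Cl)c(Cl)[nH]1 | intermediate
6 | 2-methoxy-6-(trimethylsilyl)phenyl trifluoromethanesulfonate | COc1cccc([Si](C)(C)C)c1OS(=O)(=O)C(F)(F)F | starting material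
7 | N,N-dimethylformamide | CN(C)C=O | starting material
8 | 3-methoxybenzyne (formed in the flask, not isolated) | COC1=CC=CC#C1 | intermediate
9 | 3-methoxy-N,N-dimethyl-2H-benzo[b]oxet-2-amine (racemic, formed in the flask, not isolated) | CN(C)C1Oc2cccc(OC)c12 | intermediate
10 | 6-[(dimethylamino)methylidene]-5-methoxycyclohexa-2,4-dien-1-one (formed in the flask, not isolated) | CN(C)C=C1C(=O)C=CC=C1OC | intermediate
11 | methyl 2-(4,5-dichloro-1H-pyrrole-2-carbonyl)-3-(dimethylamino)-3-(2-hydroxy-6-methoxyphenyl)propanoate (diastereomer mixture, present as phenoxide, not isolated) | COC(=O)C(C(=O)c1cc(Cl)c(Cl)[nH]1)C(N(C)C)c1c(O)cccc1OC | intermediate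
12 | 3-(4,5-dichloro-1H-pyrrole-2-carbonyl)-5-methoxy-2H-chromen-2-one | COc1cccc2oc(=O)c(C(=O)c3cc(Cl)c(Cl)[nH]3)cc12 | intermediate
13 | 3-(4,5-dichloro-1H-pyrrole-2-carbonyl)-5-methoxy-3,4-dihydro-2H-chromen-2-one (racemic at C3) | COc1cccc2OC(=O)C(C(=O)c3cc(Cl)c(Cl)[nH]3)Cc12 | intermediate
14 | 2-(4,5-dichloro-1H-pyrrole-2-carbonyl)-3-(2-hydroxy-6-methoxyphenyl)propanoic acid (racemic, formed in the flask, not isolated) | COc1cccc(O)c1CC(C(O)=O)C(=O)c1cc(Cl)c(Cl)[nH]1 | intermediate
15 | 1-(4,5-dichloro-1H-pyrrol-2-yl)-3-(2-hydroxy-6-methoxyphenyl)propan-1-one | COc1cccc(O)c1CCC(=O)c1cc(Cl)c(Cl)[nH]1 | intermediate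
16 | 4,5-dichloro-1H-pyrrole-2-carbonyl chloride | O=C(Cl)c1cc(Cl)c(Cl)[nH]1 | intermediate
17 | 1-(4,5-dichloro-1H-pyrrol-2-yl)-3-[3-(4,5-dichloro-1H-pyrrole-2-carbonyl)-2-hydroxy-6-methoxyphenyl]propan-1-one | COc1ccc(C(=O)c2cc(Cl)c(Cl)[nH]2)c(O)c1CCC(=O)c1cc(Cl)c(Cl)[nH]1 | intermediate
18 | dihydrotetrachlorizine | O=C(CCc1c(O)ccc(C(=O)c2cc(Cl)c(Cl)[nH]2)c1O)c1cc(Cl)c(Cl)[nH]1 | target

**Step count**
Total: 7 steps. Longest linear sequence: 6 steps (steps 1, 2, 3, 4, 6, 7); step 5 is a one-step branch from acid 1.

**Steps most likely to fail**

Step 2 (key step). The aryne may be consumed by N-arylation of the acidic pyrrole nitrogen or by direct arylation or acyl–alkyl insertion of the enolate before DMF captures it, and lactonisation of the adduct may stall. The fallback sets out from keto ester 5 and returns at coumarin 12. Keto ester 5 is condensed with commercial 2-hydroxy-6-methoxybenzaldehyde F1 under Knoevenagel conditions (piperidine, AcOH cat., EtOH, reflux). Condensation at the aldehyde followed by lactonisation of the phenol onto the methyl ester should give 12 with the same oxygen/carbon/oxygen pattern and without any aryne.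

Step 6. The weakly electrophilic pyrrolyl acylium may stop at O-acylation, the N–H acid chloride may self-condense, or the Lewis acid may drive cyclodehydration of the phenol onto the side-chain ketone. The fallback sets out from ketophenol 15 and returns at target 18 with the order of events inverted. Compound 15 is demethylated first (BBr3, CH2Cl2, −78 to 25 °C) to the mirror-symmetric resorcinol 1-(4,5-dichloro-1H-pyrrol-2-yl)-3-(2,6-dihydroxyphenyl)propan-1-one F2. F2 is then C-acylated with free acid 1 under Nencki-type conditions (BF3·OEt2, 80 °C, or ZnCl2/POCl3). Both open positions of F2 are equivalent and each is ortho to one hydroxyl and para to the other, so this should give 18 directly.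

Step 4. Hot aqueous acid may cause retro-Claisen cleavage of the beta-keto lactone or cyclodehydration of the product to a 4H-chromene. The fallback sets out from dihydrocoumarin 13 and returns at ketophenol 15. Compound 13 is heated with allyl alcohol in toluene (100 °C), where ring opening through the acylketene should give allyl 2-(4,5-dichloro-1H-pyrrole-2-carbonyl)-3-(2-hydroxy-6-methoxyphenyl)propanoate F3. F3 is then treated with the zerovalent palladium complex Pd(PPh3)4 and morpholine in THF at 25 °C. This Tsuji-type deallylation and decarboxylation under neutral conditions should give 15.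

**Further compounds**
F1 | step 2 | 2-hydroxy-6-methoxybenzaldehyde | COc1cccc(O)c1C=O
F2 | step 6 | 1-(4,5-dichloro-1H-pyrrol-2-yl)-3-(2,6-dihydroxyphenyl)propan-1-one | O=C(CCc1c(O)cccc1O)c1cc(Cl)c(Cl)[nH]1
F3 | step 4 | allyl 2-(4,5-dichloro-1H-pyrrole-2-carbonyl)-3-(2-hydroxy-6-methoxyphenyl)propanoate (racemic) | C=CCOC(=O)C(Cc1c(O)cccc1OC)C(=O)c1cc(Cl)c(Cl)[nH]1
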